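## Retrosynthetic overview

1. The last C–C bond is C11–aryl (drimane numbering), made by a B-alkyl Suzuki–Miyaura coupling of alkyl boronate 18 with aryl bromide 28; 28 already carries the formyl group, the protected catechol and the sulfate, so only one deprotection follows.
2. The C9–C11 bond and the C9 stereocentre come from kinetic α′-alkylation of trans-fused enone 13 with ICH2Bpin, anti to the angular methyl; the C8 methyl and the C7=C8 alkene come from conjugate reduction, enol triflate formation and Negishi methylation.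
3. Rings A and B are made in one cationic cascade (ring A closes first, ring B second) by an enantioselective proton-initiated bicyclisation of the acyclic (E)-dienyl β-keto ester 10; the ester is lost in the same flask to give ketone 12.
4. Ester 10 is built by acetylide alkylation, zirconium-catalysed carboalumination/iodination, Negishi coupling with a zinc homoenolate and a crossed Claisen condensation.
5. Arene 28 comes from catechol by SEM protection, bromination, lithiation–borylation–oxidation, ortho-bromination, ortho-formylation and sulfation.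

Assumption: the target is taken exactly as drawn, (1R,4aS,8aS) in the decalin unit (the ArCH2 group on C9 trans to the angular methyl on C10; C5 = ring-fusion CH, C8 = methyl-bearing alkene carbon, C11 = benzylic CH2), it is isolated as the free hydrogen sulfate, and the (S,S) antipode of the acid catalyst in step 5 is taken to give the (4aS,8aR) ketone (if not, its mirror image is used).

## Route

Step 1
Reactants: 1 5-bromo-2-methylpent-2-ene
Product: 2 6-methylhept-5-en-1-yne
Conditions: LiC≡CH·H2NCH2CH2NH2, DMSO, 15 °C → rt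
Reagents that add atoms: lithium acetylide (ethylenediamine complex), [Li]C#C
Why: SN2 alkylation of an acetylide by an unhindered primary homoallylic bromide; no stereocentre is formed.

Step 2
Reactants: 2 6-methylhept-5-en-1-yne
Product: 4 (1E)-1-iodo-2,6-dimethylhepta-1,5-diene, via dimethyl[(1E)-2,6-dimethylhepta-1,5-dien-1-yl]alane 3 (not isolated)
Conditions: AlMe3 (2 equiv), Cp2ZrCl2 (20 mol%), CH2Cl2, 0 °C → rt; then I2, THF, −30 → 0 °C
Reagents that add atoms: trimethylaluminium, C[Al](C)C; iodine, II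
Why: Negishi zirconium-catalysed syn-carboalumination of the terminal alkyne puts methyl and aluminium cis, and iodinolysis with retention gives the E vinyl iodide, the remote trisubstituted alkene being inert.

Step 3
Reactants: 4 (1E)-1-iodo-2,6-dimethylhepta-1,5-diene; 5 ethyl 3-iodopropanoate
Product: 7 ethyl (4E)-5,9-dimethyldeca-4,8-dienoate, via (3-ethoxy-3-oxopropyl)zinc iodide 6 (not isolated)
Conditions: 5, Zn dust (Me3SiCl-activated), THF, 35 °C; then 4, Pd(PPh3)4 (4 mol%), THF, 45 °C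
Reagents that add atoms: none
Why: Negishi sp2–sp3 cross-coupling of a zinc homoenolate with a vinyl iodide proceeds with retention of the E geometry and tolerates the ester.

Step 4
Reactants: 7 ethyl (4E)-5,9-dimethyldeca-4,8-dienoate; 8 tert-butyl acetate
Product: 10 tert-butyl (6E)-7,11-dimethyl-3-oxododeca-6,10-dienoate, via lithium 1-tert-butoxyethenolate 9 (not isolated)
Conditions: 8, LiN(i-Pr)2 (2.5 equiv), THF, −78 °C; then 7, −78 → 0 °C; aq. NH4Cl
Reagents that add atoms: none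
Why: crossed Claisen condensation of a non-self-condensing lithium ester enolate with the ethyl ester, driven by deprotonation of the β-keto ester formed; the alkenes are untouched.

Step 5
Reactants: 10 tert-butyl (6E)-7,11-dimethyl-3-oxododeca-6,10-dienoate
Product: 12 (4aS,8aR)-5,5,8a-trimethyloctahydronaphthalen-2(1H)-one, via tert-butyl (1R,4aS,8aS)-5,5,8a-trimethyl-2-oxodecahydronaphthalene-1-carboxylate 11 (not isolated)
Conditions: (S,S)-IDPi acid [imidodiphosphorimidate of two (S)-3,3′-bis[3,5-bis(trifluoromethyl)phenyl]-1,1′-bi-2-naphthol units, both nitrogen atoms on phosphorus carrying SO2CF3] (3 mol%), (CF3)3COH, −40 °C; then CF3CO2H, CH2Cl2, 40 °C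
Reagents that add atoms: none
Why: Proposed new method: the confined chiral Brønsted acid protonates the terminal trisubstituted alkene inside its anion pocket while the enol OH of the β-keto ester hydrogen-bonds to the same anion, so the chair–chair folded (E)-diene closes ring A and then ring B by anti addition across each alkene with C-attack of the enol on the C10 cation, which sets C5 and C10 (trans fusion) in one enantiomeric series, any O-cyclised enol ether re-ionising to the C–C bonded product, after which CF3CO2H cleaves the tert-butyl ester and the β-keto acid decarboxylates; the closest known reactions are the IDPi-catalysed enantioselective polyene cyclisation of homofarnesol (alcohol terminator) and the racemic SnCl4 cyclisation of geranyl acetoacetates.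

Step 6
Reactants: 12 (4aS,8aR)-5,5,8a-trimethyloctahydronaphthalen-2(1H)-one
Product: 13 (4aS,8aR)-5,5,8a-trimethyl-4a,5,6,7,8,8a-hexahydronaphthalen-2(1H)-one
Conditions: Pd(OCOCF3)2 (5 mol%), DMSO (10 mol%), O2 (1 atm), AcOH, 80 °C
Reagents that add atoms: none
Why: Stahl-type aerobic α,β-dehydrogenation (palladium enolate, then β-hydride elimination) can give only the C6=C7 enone because C10 is quaternary, and the stereocentres are not touched.

Step 7
Reactants: 13 (4aS,8aR)-5,5,8a-trimethyl-4a,5,6,7,8,8a-hexahydronaphthalen-2(1H)-one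
Product: 15 (1S,4aS,8aS)-5,5,8a-trimethyl-1-[(4,4,5,5-tetramethyl-1,3,2-dioxaborolan-2-yl)methyl]-4a,5,6,7,8,8a-hexahydronaphthalen-2(1H)-one, via lithium (4aS,8aS)-5,5,8a-trimethyl-4a,5,6,7,8,8a-hexahydronaphthalen-2-olate 14 (not isolated)
Conditions: LiN(i-Pr)2 (1.05 equiv), THF, −78 °C; then ICH2Bpin, DMPU, −78 → −20 °C
Reagents that add atoms: 2-(iodomethyl)-4,4,5,5-tetramethyl-1,3,2-dioxaborolane, CC1(C)OB(CI)OC1(C)C
Why: kinetic α′-deprotonation of the enone gives only the C8–C9 enolate, and its alkylation by the α-iodo boronate (Matteson-type enolate alkylation) occurs on the face opposite the adjacent axial angular methyl, setting C9 with the new CH2 group trans to that methyl.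

Step 8
Reactants: 15 (1S,4aS,8aS)-5,5,8a-trimethyl-1-[(4,4,5,5-tetramethyl-1,3,2-dioxaborolan-2-yl)methyl]-4a,5,6,7,8,8a-hexahydronaphthalen-2(1H)-one
Product: 17 (1S,4aS,8aS)-5,5,8a-trimethyl-1-[(4,4,5,5-tetramethyl-1,3,2-dioxaborolan-2-yl)methyl]-1,4,4a,5,6,7,8,8a-octahydronaphthalen-2-yl trifluoromethanesulfonate, via lithium (1S,4aS,8aS)-5,5,8a-trimethyl-1-[(4,4,5,5-tetramethyl-1,3,2-dioxaborolan-2-yl)methyl]-1,4,4a,5,6,7,8,8a-octahydronaphthalen-2-olate 16 (not isolated)
Conditions: LiBH(s-Bu)3 (1.1 equiv), THF, −78 °C; then PhNTf2, −78 → 0 °C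
Reagents that add atoms: N-phenylbis(trifluoromethanesulfonimide), O=S(=O)(N(c1ccccc1)S(=O)(=O)C(F)(F)F)C(F)(F)F
Why: conjugate hydride reduction of the β-unsubstituted enone gives the C7=C8 enolate regiospecifically and O-triflation traps it, so the alkene position of the target is fixed and C9 (not enolised) keeps its configuration.

Step 9
Reactants: 17 (1S,4aS,8aS)-5,5,8a-trimethyl-1-[(4,4,5,5-tetramethyl-1,3,2-dioxaborolan-2-yl)methyl]-1,4,4a,5,6,7,8,8a-octahydronaphthalen-2-yl trifluoromethanesulfonate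
Product: 18 4,4,5,5-tetramethyl-2-{[(1R,4aS,8aR)-2,5,5,8a-tetramethyl-1,4,4a,5,6,7,8,8a-octahydronaphthalen-1-yl]methyl}-1,3,2-dioxaborolane
Conditions: MeZnCl (2 equiv), Pd(PPh3)4 (5 mol%), THF, 50 °C
Reagents that add atoms: methylzinc chloride, C[Zn]Cl
Why: Negishi coupling of the enol triflate installs the C8 methyl without moving the alkene, and the alkyl pinacol boronate does not transmetalate in the absence of base.

Step 10
Reactants: 19 benzene-1,2-diol (catechol)
Product: 20 1,2-bis{[2-(trimethylsilyl)ethoxy]methoxy}benzene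
Conditions: NaH (2.3 equiv), SEMCl (2.3 equiv), DMF, 0 °C → rt
Reagents that add atoms: 2-(trimethylsilyl)ethoxymethyl chloride, C[Si](C)(C)CCOCCl
Why: Williamson-type double O-alkylation of the catecholate gives base-stable, fluoride-labile SEM ethers.

Step 11
Reactants: 20 1,2-bis{[2-(trimethylsilyl)ethoxy]methoxy}benzene
Product: 21 4-bromo-1,2-bis{[2-(trimethylsilyl)ethoxy]methoxy}benzene
Conditions: NBS (1.0 equiv), MeCN, 0 °C → rt
Reagents that add atoms: N-bromosuccinimide, O=C1CCC(=O)N1Br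
Why: electrophilic aromatic bromination of the dialkoxybenzene goes para to one oxygen, and the acid-free conditions spare the SEM ethers.

Step 12
Reactants: 21 4-bromo-1,2-bis{[2-(trimethylsilyl)ethoxy]methoxy}benzene
Product: 24 3,4-bis{[2-(trimethylsilyl)ethoxy]methoxy}phenol, via (3,4-bis{[2-(trimethylsilyl)ethoxy]methoxy}phenyl)lithium 22 (not isolated), via dimethyl (3,4-bis{[2-(trimethylsilyl)ethoxy]methoxy}phenyl)boronate 23 (not isolated)
Conditions: n-BuLi, THF, −78 °C; B(OMe)3, −78 → 0 °C; then H2O2 (30%), aq. NaOH, 0 °C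
Reagents that add atoms: hydrogen peroxide, OO
Why: bromine–lithium exchange is faster than ortho-lithiation at −78 °C, and borylation followed by oxidative 1,2-migration places the third oxygen para to one SEM ether.

Step 13
Reactants: 24 3,4-bis{[2-(trimethylsilyl)ethoxy]methoxy}phenol
Product: 25 2-bromo-4,5-bis{[2-(trimethylsilyl)ethoxy]methoxy}phenol
Conditions: NBS (1.0 equiv), CH2Cl2, −78 °C
Reagents that add atoms: N-bromosuccinimide, O=C1CCC(=O)N1Br
Why: electrophilic bromination takes the unhindered position ortho to the free OH and para to an SEM ether (the position between two oxygens is shielded), as with sesamol.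

Step 14
Reactants: 25 2-bromo-4,5-bis{[2-(trimethylsilyl)ethoxy]methoxy}phenol
Product: 26 3-bromo-2-hydroxy-5,6-bis{[2-(trimethylsilyl)ethoxy]methoxy}benzaldehyde
Conditions: MgCl2, Et3N, (CH2O)n, MeCN, 80 °C
Reagents that add atoms: paraformaldehyde (formaldehyde), C=O
Why: Casnati–Skattebøl magnesium-phenoxide-directed formylation attacks only ortho to the OH, and the single free ortho position is the one between the OH and the SEM ether.

Step 15
Reactants: 26 3-bromo-2-hydroxy-5,6-bis{[2-(trimethylsilyl)ethoxy]methoxy}benzaldehyde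
Product: 28 tetrabutylammonium 2-bromo-6-formyl-4,5-bis{[2-(trimethylsilyl)ethoxy]methoxy}phenyl sulfate, via tributylammonium 2-bromo-6-formyl-4,5-bis{[2-(trimethylsilyl)ethoxy]methoxy}phenyl sulfate 27 (not isolated)
Conditions: n-Bu3N·SO3 (2 equiv), MeCN, 80 °C; then n-Bu4NOH (1.0 equiv), MeOH, rt
Reagents that add atoms: tributylamine–sulfur trioxide, CCCC[N+](CCCC)(CCCC)S(=O)(=O)[O-]; tetrabutylammonium hydroxide, CCCC[N+](CCCC)(CCCC)CCCC.[OH-]
Why: O-sulfation of the only free phenol by an amine–SO3 complex, then cation exchange to a lipophilic, base-stable tetrabutylammonium aryl sulfate that can be chromatographed.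

Step 16
Reactants: 18 4,4,5,5-tetramethyl-2-{[(1R,4aS,8aR)-2,5,5,8a-tetramethyl-1,4,4a,5,6,7,8,8a-octahydronaphthalen-1-yl]methyl}-1,3,2-dioxaborolane; 28 tetrabutylammonium 2-bromo-6-formyl-4,5-bis{[2-(trimethylsilyl)ethoxy]methoxy}phenyl sulfate
Product: 29 tetrabutylammonium 2-formyl-3,4-bis{[2-(trimethylsilyl)ethoxy]methoxy}-6-{[(1R,4aS,8aS)-2,5,5,8a-tetramethyl-1,4,4a,5,6,7,8,8a-octahydronaphthalen-1-yl]methyl}phenyl sulfate
Conditions: Pd(OAc)2 (5 mol%), RuPhos (10 mol%), K3PO4 (3 equiv), toluene/H2O (10:1), 90 °C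
Reagents that add atoms: none
Why: B-alkyl Suzuki–Miyaura coupling, in which the bulky electron-rich phosphine favours oxidative addition of the aryl bromide and reductive elimination over β-hydride elimination, forms the C11–aryl bond; the sulfate anion, aldehyde and SEM ethers are inert to the aqueous base and no stereocentre is touched.

Step 17
Reactants: 29 tetrabutylammonium 2-formyl-3,4-bis{[2-(trimethylsilyl)ethoxy]methoxy}-6-{[(1R,4aS,8aS)-2,5,5,8a-tetramethyl-1,4,4a,5,6,7,8,8a-octahydronaphthalen-1-yl]methyl}phenyl sulfate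
Product: 31 2-formyl-3,4-dihydroxy-6-{[(1R,4aS,8aS)-2,5,5,8a-tetramethyl-1,4,4a,5,6,7,8,8a-octahydronaphthalen-1-yl]methyl}phenyl hydrogen sulfate, via tetrabutylammonium 2-formyl-3,4-dihydroxy-6-{[(1R,4aS,8aS)-2,5,5,8a-tetramethyl-1,4,4a,5,6,7,8,8a-octahydronaphthalen-1-yl]methyl}phenyl sulfate 30 (not isolated)
Conditions: n-Bu4NF (6 equiv), THF, 45 °C, argon; then Dowex 50W-X8 (H+ form), MeOH/H2O, 0 °C
Reagents that add atoms: none
Why: fluoride attack at silicon fragments each SEM ether (loss of Me3SiF, ethene and formaldehyde) under basic conditions in which an aryl sulfate monoester is stable, and a brief cold cation exchange then gives the hydrogen sulfate without acid solvolysis.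

## Compound list

1 | 5-bromo-2-methylpent-2-ene | CC(C)=CCCBr | starting material
2 | 6-methylhept-5-en-1-yne | CC(C)=CCCC#C | intermediate
3 | dimethyl[(1E)-2,6-dimethylhepta-1,5-dien-1-yl]alane | C[Al](C)/C=C(\C)CCC=C(C)C | intermediate (not isolated)
4 | (1E)-1-iodo-2,6-dimethylhepta-1,5-diene | I/C=C(\C)CCC=C(C)C | intermediate
5 | ethyl 3-iodopropanoate | CCOC(=O)CCI | starting material
6 | (3-ethoxy-3-oxopropyl)zinc iodide | CCOC(=O)CC[Zn]I | intermediate (not isolated)
7 | ethyl (4E)-5,9-dimethyldeca-4,8-dienoate | CCOC(=O)CC/C=C(\C)CCC=C(C)C | intermediate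
8 | tert-butyl acetate | CC(=O)OC(C)(C)C | starting material
9 | lithium 1-tert-butoxyethenolate | [Li]OC(=C)OC(C)(C)C | intermediate (not isolated)
10 | tert-butyl (6E)-7,11-dimethyl-3-oxododeca-6,10-dienoate | CC(C)(C)OC(=O)CC(=O)CC/C=C(\C)CCC=C(C)C | intermediate
11 | tert-butyl (1R,4aS,8aS)-5,5,8a-trimethyl-2-oxodecahydronaphthalene-1-carboxylate (trans-fused, ester equatorial) | O=C1CC[C@H]2C(C)(C)CCC[C@]2(C)[C@H]1C(=O)OC(C)(C)C | intermediate (not isolated)
12 | (4aS,8aR)-5,5,8a-trimethyloctahydronaphthalen-2(1H)-one (trans-fused) | O=C1CC[C@H]2C(C)(C)CCC[C@]2(C)C1 | intermediate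
13 | (4aS,8aR)-5,5,8a-trimethyl-4a,5,6,7,8,8a-hexahydronaphthalen-2(1H)-one | O=C1C=C[C@H]2C(C)(C)CCC[C@]2(C)C1 | intermediate
14 | lithium (4aS,8aS)-5,5,8a-trimethyl-4a,5,6,7,8,8a-hexahydronaphthalen-2-olate (cross-conjugated dienolate) | [Li]OC=1C=C[C@H]2C(C)(C)CCC[C@]2(C)C=1 | intermediate (not isolated)
15 | (1S,4aS,8aS)-5,5,8a-trimethyl-1-[(4,4,5,5-tetramethyl-1,3,2-dioxaborolan-2-yl)methyl]-4a,5,6,7,8,8a-hexahydronaphthalen-2(1H)-one (CH2B trans to the angular methyl) | O=C1C=C[C@H]2C(C)(C)CCC[C@]2(C)[C@@H]1CB3OC(C)(C)C(C)(C)O3 | intermediate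
16 | lithium (1S,4aS,8aS)-5,5,8a-trimethyl-1-[(4,4,5,5-tetramethyl-1,3,2-dioxaborolan-2-yl)methyl]-1,4,4a,5,6,7,8,8a-octahydronaphthalen-2-olate | [Li]OC1=CC[C@H]2C(C)(C)CCC[C@]2(C)[C@@H]1CB3OC(C)(C)C(C)(C)O3 | intermediate (not isolated)
17 | (1S,4aS,8aS)-5,5,8a-trimethyl-1-[(4,4,5,5-tetramethyl-1,3,2-dioxaborolan-2-yl)methyl]-1,4,4a,5,6,7,8,8a-octahydronaphthalen-2-yl trifluoromethanesulfonate | O=S(=O)(OC1=CC[C@H]2C(C)(C)CCC[C@]2(C)[C@@H]1CB3OC(C)(C)C(C)(C)O3)C(F)(F)F | intermediate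
18 | 4,4,5,5-tetramethyl-2-{[(1R,4aS,8aR)-2,5,5,8a-tetramethyl-1,4,4a,5,6,7,8,8a-octahydronaphthalen-1-yl]methyl}-1,3,2-dioxaborolane (same spatial arrangement as in 31; the 8a descriptor differs only through CIP priorities) | CC1=CC[C@H]2C(C)(C)CCC[C@]2(C)[C@@H]1CB3OC(C)(C)C(C)(C)O3 | intermediate
19 | benzene-1,2-diol (catechol) | Oc1ccccc1O | starting material
20 | 1,2-bis{[2-(trimethylsilyl)ethoxy]methoxy}benzene | C[Si](C)(C)CCOCOc1ccccc1OCOCC[Si](C)(C)C | intermediate
21 | 4-bromo-1,2-bis{[2-(trimethylsilyl)ethoxy]methoxy}benzene | C[Si](C)(C)CCOCOc1ccc(Br)cc1OCOCC[Si](C)(C)C | intermediate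
22 | (3,4-bis{[2-(trimethylsilyl)ethoxy]methoxy}phenyl)lithium | [Li]c1ccc(OCOCC[Si](C)(C)C)c(OCOCC[Si](C)(C)C)c1 | intermediate (not isolated)
23 | dimethyl (3,4-bis{[2-(trimethylsilyl)ethoxy]methoxy}phenyl)boronate | COB(OC)c1ccc(OCOCC[Si](C)(C)C)c(OCOCC[Si](C)(C)C)c1 | intermediate (not isolated)
24 | 3,4-bis{[2-(trimethylsilyl)ethoxy]methoxy}phenol | Oc1ccc(OCOCC[Si](C)(C)C)c(OCOCC[Si](C)(C)C)c1 | intermediate
25 | 2-bromo-4,5-bis{[2-(trimethylsilyl)ethoxy]methoxy}phenol | Oc1cc(OCOCC[Si](C)(C)C)c(OCOCC[Si](C)(C)C)cc1Br | intermediate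
26 | 3-bromo-2-hydroxy-5,6-bis{[2-(trimethylsilyl)ethoxy]methoxy}benzaldehyde | O=Cc1c(O)c(Br)cc(OCOCC[Si](C)(C)C)c1OCOCC[Si](C)(C)C | intermediate
27 | tributylammonium 2-bromo-6-formyl-4,5-bis{[2-(trimethylsilyl)ethoxy]methoxy}phenyl sulfate | O=Cc1c(OS(=O)(=O)[O-])c(Br)cc(OCOCC[Si](C)(C)C)c1OCOCC[Si](C)(C)C.CCCC[NH+](CCCC)CCCC | intermediate (not isolated)
28 | tetrabutylammonium 2-bromo-6-formyl-4,5-bis{[2-(trimethylsilyl)ethoxy]methoxy}phenyl sulfate | O=Cc1c(OS(=O)(=O)[O-])c(Br)cc(OCOCC[Si](C)(C)C)c1OCOCC[Si](C)(C)C.CCCC[N+](CCCC)(CCCC)CCCC | intermediate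
29 | tetrabutylammonium 2-formyl-3,4-bis{[2-(trimethylsilyl)ethoxy]methoxy}-6-{[(1R,4aS,8aS)-2,5,5,8a-tetramethyl-1,4,4a,5,6,7,8,8a-octahydronaphthalen-1-yl]methyl}phenyl sulfate | CC1=CC[C@H]2C(C)(C)CCC[C@]2(C)[C@@H]1Cc1cc(OCOCC[Si](C)(C)C)c(OCOCC[Si](C)(C)C)c(C=O)c1OS(=O)(=O)[O-].CCCC[N+](CCCC)(CCCC)CCCC | intermediate
30 | tetrabutylammonium 2-formyl-3,4-dihydroxy-6-{[(1R,4aS,8aS)-2,5,5,8a-tetramethyl-1,4,4a,5,6,7,8,8a-octahydronaphthalen-1-yl]methyl}phenyl sulfate | CC1=CC[C@H]2C(C)(C)CCC[C@]2(C)[C@@H]1Cc1cc(O)c(O)c(C=O)c1OS(=O)(=O)[O-].CCCC[N+](CCCC)(CCCC)CCCC | intermediate (not isolated)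
31 | 2-formyl-3,4-dihydroxy-6-{[(1R,4aS,8aS)-2,5,5,8a-tetramethyl-1,4,4a,5,6,7,8,8a-octahydronaphthalen-1-yl]methyl}phenyl hydrogen sulfate (CNP0018731.3) | CC1=CC[C@H]2C(C)(C)CCC[C@]2(C)[C@@H]1Cc1cc(O)c(O)c(C=O)c1OS(=O)(=O)O | target

## Step count and weak points

Total steps: 17. Longest linear sequence: 11 steps (steps 1–9, then 16 and 17); the arene branch (steps 10–15) runs in parallel.

Steps most likely to fail:

Step 5 (the proposed new bicyclisation). The risks are low enantioselectivity, O- instead of C-termination, or monocyclic products. The fallback sets out from 10 and comes back at 12. Compound 10 is cyclised with SnCl4 (CH2Cl2, 0 °C → rt, the known tin tetrachloride cyclisation of geranyl acetoacetates) to the racemic trans-fused bicyclic ester, tert-butyl rac-(1R,4aS,8aS)-5,5,8a-trimethyl-2-oxodecahydronaphthalene-1-carboxylate F1. This is cleaved and decarboxylated with CF3CO2H to the racemic ketone, rac-(4aS,8aR)-5,5,8a-trimethyloctahydronaphthalen-2(1H)-one F2. Ketalisation with (1R,2R)-1,2-diphenylethane-1,2-diol (PPTS, benzene, Dean–Stark) gives two diastereomeric dioxolanes: (4R,5R,4a′S,8a′R)-5′,5′,8a′-trimethyl-4,5-diphenyloctahydro-1′H-spiro[1,3-dioxolane-2,2′-naphthalene] F3, and its (4R,5R,4a′R,8a′S) diastereomer F4. They are separated by chromatography and crystallisation, and hydrolysis of F3 (aq. HCl, THF) returns enantiopure 12.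

Step 16 (Suzuki coupling of a β-branched primary alkyl boronate). The risks are slow transmetalation, protodeboronation or β-hydride elimination. The fallback sets out from 18 and comes back at 29. Oxidation of 18 (NaBO3·4H2O, THF/H2O) gives [(1R,4aS,8aS)-2,5,5,8a-tetramethyl-1,4,4a,5,6,7,8,8a-octahydronaphthalen-1-yl]methanol F5. Iodination (I2, PPh3, imidazole, CH2Cl2, 0 °C) gives (1R,4aS,8aS)-1-(iodomethyl)-2,5,5,8a-tetramethyl-1,4,4a,5,6,7,8,8a-octahydronaphthalene F6. F6 is joined to 28 by the known nickel-catalysed reductive cross-electrophile coupling of alkyl iodides with aryl bromides (NiBr2·MeOCH2CH2OMe 10 mol%, 4,4′-di-tert-butyl-2,2′-bipyridine, Zn, NaI, DMA, 60 °C). This goes through an alkyl radical captured at nickel and needs no boron-to-palladium transfer; it gives 29.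

Step 17 (SEM removal next to an aryl sulfate and an aldehyde). The risks are incomplete cleavage, hydroxymethylation of the electron-rich ring by the formaldehyde released, or loss of the sulfate on work-up. The fallback sets out from 18 and 26 and comes back at 31; it moves the deprotection ahead of the sulfation. Coupling of 18 with the free phenol 26 under the step 16 conditions gives 2-hydroxy-5,6-bis{[2-(trimethylsilyl)ethoxy]methoxy}-3-{[(1R,4aS,8aS)-2,5,5,8a-tetramethyl-1,4,4a,5,6,7,8,8a-octahydronaphthalen-1-yl]methyl}benzaldehyde F7. With no sulfate present, the SEM groups are removed with MgBr2·OEt2 (Et2O/MeNO2, rt) to give 2,3,6-trihydroxy-5-{[(1R,4aS,8aS)-2,5,5,8a-tetramethyl-1,4,4a,5,6,7,8,8a-octahydronaphthalen-1-yl]methyl}benzaldehyde F8. The catechol is masked in the flask with PhB(OH)2 (toluene, 4 Å sieves) as 7-hydroxy-2-phenyl-6-{[(1R,4aS,8aS)-2,5,5,8a-tetramethyl-1,4,4a,5,6,7,8,8a-octahydronaphthalen-1-yl]methyl}-1,3,2-benzodioxaborole-4-carbaldehyde F9. The one free phenol is sulfated (SO3·pyridine, pyridine, 40 °C) to pyridinium 4-formyl-2-phenyl-6-{[(1R,4aS,8aS)-2,5,5,8a-tetramethyl-1,4,4a,5,6,7,8,8a-octahydronaphthalen-1-yl]methyl}-1,3,2-benzodioxaborol-7-yl sulfate F10. Mild release of the boronate (D-sorbitol, aq. NaHCO3) and cold H+ exchange then give 31.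

## Further compounds

F1 | step 5 | tert-butyl rac-(1R,4aS,8aS)-5,5,8a-trimethyl-2-oxodecahydronaphthalene-1-carboxylate (racemate, one enantiomer drawn) | O=C1CC[C@H]2C(C)(C)CCC[C@]2(C)[C@H]1C(=O)OC(C)(C)C
F2 | step 5 | rac-(4aS,8aR)-5,5,8a-trimethyloctahydronaphthalen-2(1H)-one (racemate, one enantiomer drawn) | O=C1CC[C@H]2C(C)(C)CCC[C@]2(C)C1
F3 | step 5 | (4R,5R,4a′S,8a′R)-5′,5′,8a′-trimethyl-4,5-diphenyloctahydro-1′H-spiro[1,3-dioxolane-2,2′-naphthalene] | O1[C@H](c2ccccc2)[C@@H](c2ccccc2)OC13CC[C@H]4C(C)(C)CCC[C@]4(C)C3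
F4 | step 5 | (4R,5R,4a′R,8a′S)-5′,5′,8a′-trimethyl-4,5-diphenyloctahydro-1′H-spiro[1,3-dioxolane-2,2′-naphthalene] | O1[C@H](c2ccccc2)[C@@H](c2ccccc2)OC13CC[C@@H]4C(C)(C)CCC[C@@]4(C)C3
F5 | step 16 | [(1R,4aS,8aS)-2,5,5,8a-tetramethyl-1,4,4a,5,6,7,8,8a-octahydronaphthalen-1-yl]methanol | CC1=CC[C@H]2C(C)(C)CCC[C@]2(C)[C@@H]1CO
F6 | step 16 | (1R,4aS,8aS)-1-(iodomethyl)-2,5,5,8a-tetramethyl-1,4,4a,5,6,7,8,8a-octahydronaphthalene | CC1=CC[C@H]2C(C)(C)CCC[C@]2(C)[C@@H]1CI
F7 | step 17 | 2-hydroxy-5,6-bis{[2-(trimethylsilyl)ethoxy]methoxy}-3-{[(1R,4aS,8aS)-2,5,5,8a-tetramethyl-1,4,4a,5,6,7,8,8a-octahydronaphthalen-1-yl]methyl}benzaldehyde | CC1=CC[C@H]2C(C)(C)CCC[C@]2(C)[C@@H]1Cc1cc(OCOCC[Si](C)(C)C)c(OCOCC[Si](C)(C)C)c(C=O)c1O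
F8 | step 17 | 2,3,6-trihydroxy-5-{[(1R,4aS,8aS)-2,5,5,8a-tetramethyl-1,4,4a,5,6,7,8,8a-octahydronaphthalen-1-yl]methyl}benzaldehyde | CC1=CC[C@H]2C(C)(C)CCC[C@]2(C)[C@@H]1Cc1cc(O)c(O)c(C=O)c1O
F9 | step 17 | 7-hydroxy-2-phenyl-6-{[(1R,4aS,8aS)-2,5,5,8a-tetramethyl-1,4,4a,5,6,7,8,8a-octahydronaphthalen-1-yl]methyl}-1,3,2-benzodioxaborole-4-carbaldehyde | CC1=CC[C@H]2C(C)(C)CCC[C@]2(C)[C@@H]1Cc1cc2OB(c3ccccc3)Oc2c(C=O)c1O
F10 | step 17 | pyridinium 4-formyl-2-phenyl-6-{[(1R,4aS,8aS)-2,5,5,8a-tetramethyl-1,4,4a,5,6,7,8,8a-octahydronaphthalen-1-yl]methyl}-1,3,2-benzodioxaborol-7-yl sulfate | CC1=CC[C@H]2C(C)(C)CCC[C@]2(C)[C@@H]1Cc1cc2OB(c3ccccc3)Oc2c(C=O)c1OS(=O)(=O)[O-].c1cc[nH+]cc1
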